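The numbers were chosen freely; what happens was integrated by code.

Red's figure worth committing to is the slope of its target while crystals stand, not the level.

    2 substrate → self-condensation product (k1 = 0.0553 /M/h, Ea1 = 105 kJ/mol)
    target + catalyst ⇌ isomer of the product + catalyst, rate k2*[catalyst]*[target] forward; the back reaction follows from the equilibrium constant (k2 = 0.645 /M/h, Ea2 = 69.0 kJ/mol)
    substrate + partner ⇌ target (K3 = 0.48 /M, k3 = 0.108 /M/h, Ea3 = 103 kJ/mol, ΔH3 = −32.0 kJ/mol)
    substrate + partner ⇌ isomer of the product (K4 = 0.96 /M, k4 = 0.0679 /M/h, Ea4 = 110 kJ/mol, ΔH4 = −54.0 kJ/mol)
    crystals ⇌ target, rate k5*(cs5 - [target]) while solid is left; crystals form when [target] > cs5 (cs5 = 0.20 M, k5 = 0.261 /h)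
    (constants at 100 °C)
common to all: substrate 1.5 M; partner 1.50 equiv; catalyst 4.5 mol%; time 8.0 d
- red: temperature 85 °C
- teal: temperature 100 °C
- amber: at 85 °C until 2.5 d, from then on at 115 °C
- ochre: temperature 115 °C
- a species is counted by the substrate in it: one self-condensation product counts as two
- amounts and yields of target count crystals too
- two of one species on the left: rate k times its square, two consumed each time
- given per volume of solution although it is solid: crystals
- the constants hold at 100 °C; other temperatures follow from the activation energies and enthalpies
1. which flask leads in amount of target, in percent of the substrate charged ("all alike" within 1.5 percentage points) (red / teal / amber / ochre / all alike)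
2. how much target is there at the end, in percent of the substrate charged: red
3. how much target is there at the end, in percent of the substrate charged: teal
4. how much target is there at the end, in percent of the substrate charged: amber
5. how much target is there at the end, in percent of the substrate charged: ochre

While crystals stand, dissolved target stays near its solubility, 0.20 M, and the isomer exchanges with it. Partner is taken as frozen, and substrate should then sit near the value its equilibrium with partner and target allows, a pre-equilibrium. Self-condensation takes substrate out of this pool and the crystals make up the loss. The quantity to reckon is the drain, the fraction of the charged substrate passing per unit time into self-condensation product at that frozen substrate level: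

substrate ≈ solubility / (equilibrium constant of target × partner)
drain = 2 × self-condensation constant × substrate² / substrate charged

Which numbers must be good? An error in the self-condensation constant passes into the drain unchanged. Errors in solubility, equilibrium constant and partner count twice, since substrate is squared. Catalyst loading and the isomerisation constant do not stand in the formula. Neither does the forward constant, provided capture by partner outruns self-condensation. The corrections to red's temperature matter: the self-condensation constant falls from 0.0553 /M/h to 0.0134 /M/h, a factor 4.13, and the equilibrium constant rises from 0.48 /M to 0.739 /M, which raises its square by a factor 2.37.

The numbers for red at 85 °C, with partner frozen halfway between its excess and its charge: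

equilibrium constant 0.739 /M; self-condensation constant 0.0134 /M/h
partner 1.50 M; substrate 0.180 M, or 12.0% of the charge
drain 0.0139 /d; over the second half of the time, 5.58%

The freezing is fair because a substrate is captured by partner at 0.0403 /h, faster than it self-condenses at 0.00483 /h. This reckoning gives a slope and no final figure.

The forecast puts red ahead, with 21% in red, 7% in teal, 2% in amber and 1.5% in ochre, on the ground that “the irreversible self-condensation slowly drains that pool”.

The simulation also leads with red: 23.1% in red, 7.03% in teal, 2.14% in amber, 1.50% in ochre. Red's target reads 28.9% at 4.00 d and 23.1% at 8.00 d, a fall of 5.8 percentage points against the reckoned 5.58%, while substrate reads 11.5% and crystals 9.99%. By this step alone, the exchange of dissolved target and isomer in amber relaxes at 8.00 d with a half-life of 0.169 d, short against 8.0 d, while amber's self-condensation product reaches 91.5%.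

Amber's neighbour, read at 50 h, before the change at 2.5 d and so still at 85 °C like red, holds 18.4% of crystals. The drain, carried back from red's 28.9%, gives 31.6% there, and the simulation gives 31.6%.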